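**Strategy.** With isochromene numbering (C1, O2, C3, C4, C4a, C5–C8, C8a), the carbocycle C4a–C5–C6–C7–C8–C8a of the target is a 4-alkylidenecyclohex-2-enone: C6 ketone, C5=C4a enone and exocyclic C8a=C1. That is the retron of a rhodium-catalysed [4+2] annulation of a 4-alkynal with an alkyne. The key step joins an open-chain aldehyde that already carries both stereocentres (C6 formyl, C7, C8, C8a≡C1 alkynylboronate) with a terminal diyne ester (C5≡C4a–C4≡C3), forming C5–C6 and C4a–C8a in one operation. Oxidation of the C1–B bond and 6-endo closure of the resulting enol onto C3 then build the pyran ring. The stereocentres come from (S)-lactic acid by dioxolanone enolate aldol chemistry.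

Key step: step 13

Remark on the chemistry: the target is (7R,8R), with the C7 hydroxyl and the C8 acyloxy group cis on the ring; in an open C6–C7–C8–C8a chain this corresponds to the anti (erythro) diol. The aldol of step 2 is assumed to pass through a closed chair transition state.

**Step 1**
Reactants: 1 (S)-lactic acid; 2 pivalaldehyde
Product: 3 (2S,5S)-2-tert-butyl-5-methyl-1,3-dioxolan-4-one (cis)
Conditions: p-TsOH (cat.), pentane, reflux, Dean–Stark; recrystallisation of the cis isomer
Reagents that add atoms: none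
Why: Acid-catalysed acetalisation under thermodynamic control favours the cis-2,5-disubstituted dioxolanone, so the lactate centre fixes the acetal centre as (2S) (self-regeneration of stereocentres).

**Step 2**
Reactants: 3 (2S,5S)-2-tert-butyl-5-methyl-1,3-dioxolan-4-one; 4 3-(trimethylsilyl)prop-2-ynal
Product: 6 (2S,5R)-2-tert-butyl-5-[(1R)-1-hydroxy-3-(trimethylsilyl)prop-2-yn-1-yl]-5-methyl-1,3-dioxolan-4-one, via lithium enolate 5 (not isolated)
Conditions: LiN(i-Pr)2, THF, −78 °C; then 4, −78 °C; aq. NH4Cl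
Reagents that add atoms: none
Why: In this dioxolanone enolate aldol addition the aldehyde attacks anti to the tert-butyl group, which rebuilds the quaternary centre (C7) with retention as (R), and a Zimmerman–Traxler chair with the alkynyl group equatorial should place the new hydroxyl syn to the methyl group, i.e. (1R) at C8.

**Step 3**
Reactants: 7 ethyl orsellinate (ethyl 2,4-dihydroxy-6-methylbenzoate)
Product: 8 ethyl 2,4-bis[(4-methoxybenzyl)oxy]-6-methylbenzoate
Conditions: 4-methoxybenzyl chloride, K2CO3, NaI (cat.), DMF, 70 °C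
Reagents that add atoms: 4-methoxybenzyl chloride, COc1ccc(CCl)cc1
Why: Williamson etherification of both phenols gives acid-labile PMB ethers that can leave at the end together with the other protecting groups.

**Step 4**
Reactants: 8 ethyl 2,4-bis[(4-methoxybenzyl)oxy]-6-methylbenzoate
Product: 9 2,4-bis[(4-methoxybenzyl)oxy]-6-methylbenzoic acid
Conditions: KOH, EtOH/H2O, reflux; then aq. KHSO4 to pH 3–4, 0 °C
Reagents that add atoms: potassium hydroxide, [K+].[OH-]
Why: Saponification of the hindered ester needs forcing basic conditions, which the benzyl-type ethers tolerate.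

**Step 5**
Reactants: 6 aldol adduct; 9 2,4-bis[(4-methoxybenzyl)oxy]-6-methylbenzoic acid
Product: 11 (1R)-1-[(2S,4R)-2-tert-butyl-4-methyl-5-oxo-1,3-dioxolan-4-yl]-3-(trimethylsilyl)prop-2-yn-1-yl 2,4-bis[(4-methoxybenzyl)oxy]-6-methylbenzoate, via acid chloride 10 (not isolated)
Conditions: 9, 1-chloro-N,N,2-trimethylprop-1-en-1-amine, CH2Cl2, 0 °C to rt; then 6, Et3N, DMAP (cat.), CH2Cl2, rt to 40 °C
Reagents that add atoms: none
Why: The acid chloride is formed under neutral conditions and acylates the secondary propargylic alcohol by nucleophilic catalysis (Steglich-type) without touching the C8–H bond, so the (R) configuration is retained.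

**Step 6**
Reactants: 11 silylalkyne ester
Product: 12 (1R)-1-[(2S,4R)-2-tert-butyl-4-methyl-5-oxo-1,3-dioxolan-4-yl]prop-2-yn-1-yl 2,4-bis[(4-methoxybenzyl)oxy]-6-methylbenzoate
Conditions: Bu4NF, AcOH, THF, 0 °C
Reagents that add atoms: none
Why: Fluoride-induced protodesilylation of the C(sp)–Si bond under acetic acid buffering spares the acylal lactone and the hindered aryl ester.

**Step 7**
Reactants: 12 terminal alkyne
Product: 14 (1R)-1-[(2S,4R)-2-tert-butyl-4-methyl-5-oxo-1,3-dioxolan-4-yl]-3-(4,4,5,5-tetramethyl-1,3,2-dioxaborolan-2-yl)prop-2-yn-1-yl 2,4-bis[(4-methoxybenzyl)oxy]-6-methylbenzoate, via lithium acetylide 13 (not isolated)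
Conditions: LiN(SiMe3)2 (1.05 equiv), THF, −78 °C; 2-isopropoxy-4,4,5,5-tetramethyl-1,3,2-dioxaborolane; then HCl in Et2O, −78 °C to rt; used crude
Reagents that add atoms: 2-isopropoxy-4,4,5,5-tetramethyl-1,3,2-dioxaborolane, CC(C)OB1OC(C)(C)C(C)(C)O1
Why: The non-nucleophilic silylamide removes only the acetylenic proton (the most acidic one, no toluate deprotonation), the acetylide adds to the borate and anhydrous acid collapses the ate complex to the alkynylboronate (acetylide borylation).

**Step 8**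
Reactants: 14 alkynylboronate dioxolanone
Product: 16 (2R,3R)-2-hydroxy-2-methyl-1-oxo-5-(4,4,5,5-tetramethyl-1,3,2-dioxaborolan-2-yl)pent-4-yn-3-yl 2,4-bis[(4-methoxybenzyl)oxy]-6-methylbenzoate, via lactol 15 (not isolated)
Conditions: i-Bu2AlH (1.1 equiv), CH2Cl2, −78 °C; aq. potassium sodium tartrate (KNaC4H4O6); concentration under vacuum
Reagents that add atoms: none
Why: Hydride reduces the activated acylal carbonyl to the lactol far faster than the hindered, electron-rich aryl ester, and the lactol collapses to the α-hydroxy aldehyde with loss of volatile pivalaldehyde (retro-hemiacetalisation).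

**Step 9**
Reactants: 16 α-hydroxy aldehyde
Product: 17 (2R,3R)-2-methyl-1-oxo-5-(4,4,5,5-tetramethyl-1,3,2-dioxaborolan-2-yl)-2-(triethylsilyloxy)pent-4-yn-3-yl 2,4-bis[(4-methoxybenzyl)oxy]-6-methylbenzoate
Conditions: Et3SiOTf (1.2 equiv), 2,6-lutidine, CH2Cl2, −78 °C
Reagents that add atoms: triethylsilyl trifluoromethanesulfonate, CC[Si](CC)(CC)OS(=O)(=O)C(F)(F)F
Why: Silylation of the tertiary alcohol with the silyl triflate and a hindered base blocks α-ketol rearrangement and chelation of rhodium in the annulation.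

**Step 10**
Reactants: 18 1,4-bis(trimethylsilyl)buta-1,3-diyne
Product: 20 5-(trimethylsilyl)penta-2,4-diynal, via lithium diynide 19 (not isolated)
Conditions: MeLi·LiBr (1.0 equiv), THF, −78 °C to rt; DMF, −78 °C; aq. NH4Cl
Reagents that add atoms: N,N-dimethylformamide, CN(C)C=O
Why: One C(sp)–Si bond is cleaved selectively by methyllithium and the lithium acetylide is formylated with the formamide (Bouveault-type formylation).

**Step 11**
Reactants: 20 5-(trimethylsilyl)penta-2,4-diynal; 21 tert-butyl (triphenyl-λ5-phosphanylidene)acetate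
Product: 22 tert-butyl (2E)-7-(trimethylsilyl)hept-2-ene-4,6-diynoate
Conditions: CH2Cl2, 0 °C to rt
Reagents that add atoms: none
Why: Wittig olefination with a stabilised ylide should give the (E)-enoate.

**Step 12**
Reactants: 22 silyl enediynoate
Product: 23 tert-butyl (2E)-hept-2-ene-4,6-diynoate
Conditions: K2CO3 (0.1 equiv), MeOH/THF, 0 °C, 15 min; kept in CH2Cl2 solution and used at once
Reagents that add atoms: none
Why: Base-catalysed methanolysis of the C(sp)–Si bond is fast for conjugated diynes, and the terminal diyne is kept in solution because it polymerises when concentrated.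

**Step 13**
Reactants: 17 silyloxy 4-alkynal; 23 tert-butyl (2E)-hept-2-ene-4,6-diynoate
Product: 24 tert-butyl (2E)-5-[(4R,5R,6Z)-5-{2,4-bis[(4-methoxybenzyl)oxy]-6-methylbenzoyloxy}-4-methyl-3-oxo-6-[(4,4,5,5-tetramethyl-1,3,2-dioxaborolan-2-yl)methylidene]-4-(triethylsilyloxy)cyclohex-1-en-1-yl]pent-2-en-4-ynoate
Conditions: [Rh(dppe)]2(BF4)2 (5 mol %), CH2Cl2, rt; 23 (3 equiv) added over 4 h
Reagents that add atoms: none
Why: Oxidative addition of the aldehyde C–H bond of 17 to monovalent rhodium gives an acylrhodium hydride, syn hydrorhodation of the tethered alkynylboronate (H to C1, Rh to C8a) gives a five-membered acyl(alkenyl)rhodium metallacycle, the terminal triple bond of 23 inserts so that the acyl carbon C6 bonds to the unsubstituted terminus C5, and C(sp2)–C(sp2) reductive elimination forms C4a–C8a. The closest known reaction type is the rhodium-catalysed [4+2] annulation of 4-alkynals with alkynes to 4-alkylidenecyclohex-2-enones, a family in which 4-alkynals oxygenated at C3 form the same acylrhodium intermediates. The carbocycle (C4a–C5–C6–C7–C8–C8a) closes by reductive elimination from a seven-membered rhodacycle, a formal [4+2] of the four carbons C6–C7–C8–C8a with the two carbons C5–C4a. No stereocentre is created: C7 is quaternary and C8 is not acidic under the neutral conditions, so both are carried through, and the exocyclic C8a=C1 geometry (boron cis to C8) follows from the syn addition of Rh–H. The step needs the right regiochemistry of the diyne (acyl migration to the unhindered CH terminus should leave rhodium on the carbon stabilised by the adjacent alkynyl group), reaction at the terminal and not the internal triple bond (sterics), and annulation in preference to intramolecular hydroacylation (non-coordinating solvent and excess alkyne).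

**Step 14**
Reactants: 24 alkenylboronate
Product: 26 tert-butyl (2E)-3-[(7R,8R)-8-{2,4-bis[(4-methoxybenzyl)oxy]-6-methylbenzoyloxy}-7-methyl-6-oxo-7-(triethylsilyloxy)-7,8-dihydro-6H-isochromen-3-yl]prop-2-enoate, via enol 25 (not isolated)
Conditions: 30% H2O2, pH 7 phosphate buffer, THF, 0 °C; extractive work-up; then AgOTf (10 mol %), CH2Cl2, rt
Reagents that add atoms: hydrogen peroxide, OO
Why: Oxidation of the alkenyl C–B bond (1,2-boronate shift) unveils the C1 enol of a vinylogous acid, whose oxygen adds 6-endo-dig to the silver-activated C3≡C4 bond (cycloisomerisation of the o-alkynyl carbonyl type) to give the fully conjugated pyran, which should also be the thermodynamic product.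

**Step 15**
Reactants: 26 protected target
Product: 27 (2E)-3-[(7R,8R)-8-(2,4-dihydroxy-6-methylbenzoyloxy)-7-hydroxy-7-methyl-6-oxo-7,8-dihydro-6H-isochromen-3-yl]prop-2-enoic acid
Conditions: TFA/CH2Cl2 (1:1), 1,3,5-trimethoxybenzene (3 equiv), 0 °C to rt; aqueous work-up
Reagents that add atoms: none
Why: Acidolysis removes both PMB ethers (cation trapped by the arene), the tert-butyl ester and the triethylsilyl ether in one operation, while the orsellinate stays on the secondary O8, the favoured site of a cis-diol monoester.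

**Compound list**
1 | (S)-lactic acid | C[C@H](O)C(=O)O | starting material
2 | pivalaldehyde | CC(C)(C)C=O | starting material
3 | (2S,5S)-2-tert-butyl-5-methyl-1,3-dioxolan-4-one | C[C@@H]1O[C@H](C(C)(C)C)OC1=O | intermediate
4 | 3-(trimethylsilyl)prop-2-ynal | C[Si](C)(C)C#CC=O | starting material
5 | lithium (2S)-2-tert-butyl-5-methyl-1,3-dioxol-4-olate (enolate of 3) | CC1=C(O[Li])O[C@@H](C(C)(C)C)O1 | intermediate
6 | (2S,5R)-2-tert-butyl-5-[(1R)-1-hydroxy-3-(trimethylsilyl)prop-2-yn-1-yl]-5-methyl-1,3-dioxolan-4-one | C[C@]1([C@H](O)C#C[Si](C)(C)C)O[C@H](C(C)(C)C)OC1=O | intermediate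
7 | ethyl orsellinate | CCOC(=O)c1c(C)cc(O)cc1O | starting material
8 | ethyl 2,4-bis[(4-methoxybenzyl)oxy]-6-methylbenzoate | CCOC(=O)c1c(C)cc(OCc2ccc(OC)cc2)cc1OCc1ccc(OC)cc1 | intermediate
9 | 2,4-bis[(4-methoxybenzyl)oxy]-6-methylbenzoic acid | Cc1cc(OCc2ccc(OC)cc2)cc(OCc2ccc(OC)cc2)c1C(=O)O | intermediate
10 | 2,4-bis[(4-methoxybenzyl)oxy]-6-methylbenzoyl chloride | Cc1cc(OCc2ccc(OC)cc2)cc(OCc2ccc(OC)cc2)c1C(=O)Cl | intermediate
11 | (1R)-1-[(2S,4R)-2-tert-butyl-4-methyl-5-oxo-1,3-dioxolan-4-yl]-3-(trimethylsilyl)prop-2-yn-1-yl 2,4-bis[(4-methoxybenzyl)oxy]-6-methylbenzoate | C[C@]1([C@H](OC(=O)c2c(C)cc(OCc3ccc(OC)cc3)cc2OCc3ccc(OC)cc3)C#C[Si](C)(C)C)O[C@H](C(C)(C)C)OC1=O | intermediate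
12 | (1R)-1-[(2S,4R)-2-tert-butyl-4-methyl-5-oxo-1,3-dioxolan-4-yl]prop-2-yn-1-yl 2,4-bis[(4-methoxybenzyl)oxy]-6-methylbenzoate | C[C@]1([C@H](OC(=O)c2c(C)cc(OCc3ccc(OC)cc3)cc2OCc3ccc(OC)cc3)C#C)O[C@H](C(C)(C)C)OC1=O | intermediate
13 | lithium acetylide of 12 | C[C@]1([C@H](OC(=O)c2c(C)cc(OCc3ccc(OC)cc3)cc2OCc3ccc(OC)cc3)C#C[Li])O[C@H](C(C)(C)C)OC1=O | intermediate
14 | (1R)-1-[(2S,4R)-2-tert-butyl-4-methyl-5-oxo-1,3-dioxolan-4-yl]-3-(4,4,5,5-tetramethyl-1,3,2-dioxaborolan-2-yl)prop-2-yn-1-yl 2,4-bis[(4-methoxybenzyl)oxy]-6-methylbenzoate | C[C@]1([C@H](OC(=O)c2c(C)cc(OCc3ccc(OC)cc3)cc2OCc3ccc(OC)cc3)C#CB2OC(C)(C)C(C)(C)O2)O[C@H](C(C)(C)C)OC1=O | intermediate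
15 | lactol of 14 (5-hydroxy-1,3-dioxolane, both hemiacetal epimers) | C[C@]1([C@H](OC(=O)c2c(C)cc(OCc3ccc(OC)cc3)cc2OCc3ccc(OC)cc3)C#CB2OC(C)(C)C(C)(C)O2)O[C@H](C(C)(C)C)OC1O | intermediate
16 | (2R,3R)-2-hydroxy-2-methyl-1-oxo-5-(4,4,5,5-tetramethyl-1,3,2-dioxaborolan-2-yl)pent-4-yn-3-yl 2,4-bis[(4-methoxybenzyl)oxy]-6-methylbenzoate | O=C[C@](C)(O)[C@H](OC(=O)c1c(C)cc(OCc2ccc(OC)cc2)cc1OCc1ccc(OC)cc1)C#CB1OC(C)(C)C(C)(C)O1 | intermediate
17 | (2R,3R)-2-methyl-1-oxo-5-(4,4,5,5-tetramethyl-1,3,2-dioxaborolan-2-yl)-2-(triethylsilyloxy)pent-4-yn-3-yl 2,4-bis[(4-methoxybenzyl)oxy]-6-methylbenzoate | O=C[C@](C)(O[Si](CC)(CC)CC)[C@H](OC(=O)c1c(C)cc(OCc2ccc(OC)cc2)cc1OCc1ccc(OC)cc1)C#CB1OC(C)(C)C(C)(C)O1 | intermediate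
18 | 1,4-bis(trimethylsilyl)buta-1,3-diyne | C[Si](C)(C)C#CC#C[Si](C)(C)C | starting material
19 | lithium 4-(trimethylsilyl)buta-1,3-diyn-1-ide | C[Si](C)(C)C#CC#C[Li] | intermediate
20 | 5-(trimethylsilyl)penta-2,4-diynal | C[Si](C)(C)C#CC#CC=O | intermediate
21 | tert-butyl (triphenyl-λ5-phosphanylidene)acetate | CC(C)(C)OC(=O)C=P(c1ccccc1)(c1ccccc1)c1ccccc1 | starting material
22 | tert-butyl (2E)-7-(trimethylsilyl)hept-2-ene-4,6-diynoate | CC(C)(C)OC(=O)/C=C/C#CC#C[Si](C)(C)C | intermediate
23 | tert-butyl (2E)-hept-2-ene-4,6-diynoate | CC(C)(C)OC(=O)/C=C/C#CC#C | intermediate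
24 | tert-butyl (2E)-5-[(4R,5R,6Z)-5-{2,4-bis[(4-methoxybenzyl)oxy]-6-methylbenzoyloxy}-4-methyl-3-oxo-6-[(4,4,5,5-tetramethyl-1,3,2-dioxaborolan-2-yl)methylidene]-4-(triethylsilyloxy)cyclohex-1-en-1-yl]pent-2-en-4-ynoate | O=C1C=C(C#C/C=C/C(=O)OC(C)(C)C)/C(=C/B2OC(C)(C)C(C)(C)O2)[C@@H](OC(=O)c2c(C)cc(OCc3ccc(OC)cc3)cc2OCc3ccc(OC)cc3)[C@@]1(C)O[Si](CC)(CC)CC | intermediate
25 | C1 enol of the oxidised annulation product (6-hydroxymethylidene analogue of 24) | O=C1C=C(C#C/C=C/C(=O)OC(C)(C)C)C(=CO)[C@@H](OC(=O)c2c(C)cc(OCc3ccc(OC)cc3)cc2OCc3ccc(OC)cc3)[C@@]1(C)O[Si](CC)(CC)CC | intermediate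
26 | tert-butyl (2E)-3-[(7R,8R)-8-{2,4-bis[(4-methoxybenzyl)oxy]-6-methylbenzoyloxy}-7-methyl-6-oxo-7-(triethylsilyloxy)-7,8-dihydro-6H-isochromen-3-yl]prop-2-enoate | Cc1cc(OCc2ccc(OC)cc2)cc(OCc2ccc(OC)cc2)c1C(=O)O[C@@H]1C2=COC(/C=C/C(=O)OC(C)(C)C)=CC2=CC(=O)[C@]1(C)O[Si](CC)(CC)CC | intermediate
27 | (2E)-3-[(7R,8R)-8-(2,4-dihydroxy-6-methylbenzoyloxy)-7-hydroxy-7-methyl-6-oxo-7,8-dihydro-6H-isochromen-3-yl]prop-2-enoic acid | Cc1cc(O)cc(O)c1C(=O)O[C@@H]1C2=COC(/C=C/C(=O)O)=CC2=CC(=O)[C@]1(C)O | target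

**Totals.** 15 steps in all; longest linear sequence 10 steps (1, 2, 5, 6, 7, 8, 9, 13, 14, 15).

**Steps most likely to fail**

Step 13. The alkyne may insert with the opposite regiochemistry, the terminal diyne may oligomerise on the cationic rhodium, or the acylrhodium hydride may close intramolecularly before it meets the diyne. The fallback makes the same two bonds by C–C instead of C–H activation. It sets out from 17, which is cyclised by syn hydroacylation with [Rh((R)-BINAP)]BF4 in CH2Cl2 to the (borylmethylidene)cyclobutanone F1. F1 is then treated with Ni(cod)2/PCy3 and 23 in toluene at 90 °C. Zerovalent nickel couples the ketone carbon with the alkyne carbon remote from the conjugating alkynyl group (C6–C5), β-carbon elimination cleaves the strained C6–C8a bond, and reductive elimination forms C8a–C4a. The route is rejoined at 24.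

Step 14. The free enol may lose the C8 aroyloxy group by β-elimination, the enone may be over-oxidised, or the ring may close 5-exo at C4. The fallback replaces π-acid catalysis by electrophile-driven closure. It sets out from crude 25 (made from 24 as in step 14), which is treated with I2 and NaHCO3 in MeCN at 0 °C to give the 4-iodo derivative of 26, F2, by 6-endo iodocyclisation. The iodine is then removed with Bu3SnH and Pd(PPh3)4 (cat.) in THF, and the route is rejoined at 26.

Step 2. Facial selectivity on the small alkynyl aldehyde may be poor, giving C8 epimers. The fallback sets the carbinol centre by catalyst control. It sets out from the epimer mixture of 6, which is oxidised with Dess–Martin periodinane to the ynone F3. F3 is reduced by Noyori transfer hydrogenation with RuCl[(S,S)-TsDPEN](p-cymene) in HCO2H/Et3N, the alkynyl group acting as the π-directing substituent, which should deliver the (1R) carbinol. The route is rejoined at 6.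

**Further compounds**
F1 | step 13 | (1R,2R,4E)-2-methyl-3-oxo-4-[(4,4,5,5-tetramethyl-1,3,2-dioxaborolan-2-yl)methylidene]-2-(triethylsilyloxy)cyclobutyl 2,4-bis[(4-methoxybenzyl)oxy]-6-methylbenzoate | O=C1/C(=C/B2OC(C)(C)C(C)(C)O2)[C@@H](OC(=O)c2c(C)cc(OCc3ccc(OC)cc3)cc2OCc3ccc(OC)cc3)[C@@]1(C)O[Si](CC)(CC)CC
F2 | step 14 | tert-butyl (2E)-3-[(7R,8R)-8-{2,4-bis[(4-methoxybenzyl)oxy]-6-methylbenzoyloxy}-4-iodo-7-methyl-6-oxo-7-(triethylsilyloxy)-7,8-dihydro-6H-isochromen-3-yl]prop-2-enoate | Cc1cc(OCc2ccc(OC)cc2)cc(OCc2ccc(OC)cc2)c1C(=O)O[C@@H]1C2=COC(/C=C/C(=O)OC(C)(C)C)=C(I)C2=CC(=O)[C@]1(C)O[Si](CC)(CC)CC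
F3 | step 2 | (2S,5R)-2-tert-butyl-5-methyl-5-[3-(trimethylsilyl)prop-2-ynoyl]-1,3-dioxolan-4-one | C[C@]1(C(=O)C#C[Si](C)(C)C)O[C@H](C(C)(C)C)OC1=O
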